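## Retrosynthetic overview

1. Target ⇒ open-chain (6Z)-2,3-epoxyfarnesyl bromide. One Br+-triggered cascade builds the bromocyclohexane first (C5a–C6 bond), then a six-membered epoxonium ring (O–C9a bond), and finally expands that oxane to the oxepene (ring oxygen moves from C3 to C2, H-4 is lost).
2. Epoxy bromide ⇒ (2E,6Z)-farnesol. Sharpless epoxidation sets C2, the one stereocentre carried into the cascade; then OH → Br. The 6Z olefin encodes the cis ring fusion.
3. (2E,6Z)-Farnesol ⇒ (Z)-C9 vinyl iodide + C6 dienol (B-alkyl Suzuki coupling).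
4. Vinyl iodide ⇒ 5-bromo-2-methylpent-2-ene + propyne (syn-carbocupration, iodination); dienol ⇒ (E)-3-methylpent-2-en-4-yn-1-ol (semi-hydrogenation).

Assumption: the SMILES is read literally as (2R,5aR,7S,9aS), i.e. H-5a, CH3-9a and Br-7 mutually cis (cis-fused rings); ring compounds carry benzoxepine locants, open-chain ones farnesane locants.

## Route

Step 1
Reactants: 1 5-bromo-2-methylpent-2-ene; 2 propyne
Product: 6 (1Z)-1-iodo-2,6-dimethylhepta-1,5-diene, via (4-methylpent-3-enyl)magnesium bromide 3 (not isolated), via (4-methylpent-3-enyl)copper 4 (not isolated), via (Z)-(2,6-dimethylhepta-1,5-dienyl)copper 5 (not isolated)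
Conditions: Mg, Et2O, 35 °C; CuBr·SMe2, Et2O, −45 °C; propyne, −25 °C, 3 h; I2, THF, −50 → 0 °C
Reagents that add atoms: iodine, [I][I]
Why: Normant carbocupration adds the alkylcopper syn across propyne with copper on the terminal carbon, and iodinolysis with retention gives the Z iodide (chain cis to iodine, typically >98:2), the geometry that later dictates the cis ring fusion.

Step 2
Reactants: 7 (2E)-3-methylpent-2-en-4-yn-1-ol
Product: 8 (2E)-3-methylpenta-2,4-dien-1-ol
Conditions: H2 (1 atm, stopped at 1.0 equiv), 5% Pd/CaCO3 poisoned with Pb(OAc)2, quinoline, Et2O, 0 °C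
Reagents that add atoms: none
Why: Lindlar-type semi-hydrogenation of a terminal alkyne stops at the vinyl group and leaves the trisubstituted E olefin and the alcohol untouched.

Step 3
Reactants: 8 (2E)-3-methylpenta-2,4-dien-1-ol; 6 (1Z)-1-iodo-2,6-dimethylhepta-1,5-diene
Product: 10 (2E,6Z)-3,7,11-trimethyldodeca-2,6,10-trien-1-ol, via bis(9-BBN) adduct 9 (not isolated)
Conditions: 9-BBN-H (2.2 equiv), THF, 0 °C → rt; then 6, Pd(dppf)Cl2 (5 mol%), 3 M aq NaOH, THF, rt
Reagents that add atoms: none
Why: The first equivalent of 9-BBN-H borylates the OH (H2 is lost), the second hydroborates only the monosubstituted diene terminus (anti-Markovnikov), and B-alkyl Suzuki–Miyaura coupling joins it to the vinyl iodide with retention of the Z geometry while aqueous base cleaves the O–B bond; no stereocentre is formed.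

Step 4
Reactants: 10 (2E,6Z)-3,7,11-trimethyldodeca-2,6,10-trien-1-ol
Product: 11 [(2S,3S)-3-[(3Z)-4,8-dimethylnona-3,7-dien-1-yl]-3-methyloxiran-2-yl]methanol
Conditions: Ti(OiPr)4 (5 mol%), L-(+)-DET (7.5 mol%), t-BuOOH, 4 Å MS, CH2Cl2, −20 °C
Reagents that add atoms: tert-butyl hydroperoxide, CC(C)(C)OO
Why: Katsuki–Sharpless asymmetric epoxidation is directed by the allylic OH to the 2,3-olefin only, and the L-(+)-tartrate catalyst delivers oxygen to the face that gives the (2S,3S) epoxide (as with geraniol, expected about 90–95% ee), which fixes the future C2.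

Step 5
Reactants: 11 [(2S,3S)-3-[(3Z)-4,8-dimethylnona-3,7-dien-1-yl]-3-methyloxiran-2-yl]methanol
Product: 12 (2R,3S)-2-(bromomethyl)-3-[(3Z)-4,8-dimethylnona-3,7-dien-1-yl]-3-methyloxirane
Conditions: PPh3, CBr4, 2,6-lutidine (cat.), CH2Cl2, −20 → 0 °C
Reagents that add atoms: carbon tetrabromide, BrC(Br)(Br)Br
Why: Appel reaction: bromide displaces the alkoxyphosphonium at the primary carbon (SN2) while the epoxide and C2 are untouched (the C2 descriptor changes from S to R only through CIP priorities), and lutidine buffers traces of HBr.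

Step 6
Reactants: 12 (2R,3S)-2-(bromomethyl)-3-[(3Z)-4,8-dimethylnona-3,7-dien-1-yl]-3-methyloxirane
Product: 15 (2R,5aR,7S,9aS)-7-bromo-2-(bromomethyl)-3,6,6,9a-tetramethyl-2,5,5a,6,7,8,9,9a-octahydro-1-benzoxepine, via epoxonium ion 13 (not isolated), via C3 oxepanyl cation 14 (not isolated)
Conditions: NBS (1.05 equiv), HFIP, 4 Å MS, 0 °C, 0.01 M, 15 min; chromatography (SiO2, then AgNO3–SiO2)
Reagents that add atoms: N-bromosuccinimide, O=C1CCC(=O)N1Br
Why: Proposed new method: NBS activated by hydrogen bonding to HFIP transfers Br+ to the terminal isopropylidene olefin; the Z olefin opens this bromonium anti through a chair transition state (C5a–C6 bond, Br equatorial, side chain axial) and the tertiary C9a cation is captured anti by the epoxide oxygen to give epoxonium 13 (six-membered ring O–C3–C4–C5–C5a–C9a), which places H-5a, CH3-9a and Br-7 all cis; the tertiary O–C3 bond of 13 then breaks so that the ring oxygen stays on C2 (a 1,2-shift of the ring oxygen from C3 to C2, oxane → oxepane, cation 14) and H-4 is lost to succinimide anion (E1, Zaitsev) to give the endocyclic olefin, while C2 keeps its Sharpless configuration because its C–O bond never breaks; the remote C2 centre should not bias the bromonium face, so 15 is expected with its carbocycle-antipodal diastereomer (about 1:1) and is separated by chromatography; the closest known reactions are bromonium-initiated polyene cyclisations terminated by hydroxyl groups and NBS/HFIP bromonium-initiated epoxide-opening cascades that run through epoxonium ions, but an epoxide has not been used as the terminating nucleophile of a carbocyclisation with eliminative ring expansion.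

## Compound list

1 | 5-bromo-2-methylpent-2-ene | CC(C)=CCCBr | starting material
2 | propyne | CC#C | starting material
3 | (4-methylpent-3-enyl)magnesium bromide | CC(C)=CCC[Mg]Br | intermediate (not isolated)
4 | (4-methylpent-3-enyl)copper (as its MgBr2 complex) | CC(C)=CCC[Cu] | intermediate (not isolated)
5 | (Z)-(2,6-dimethylhepta-1,5-dienyl)copper | CC(C)=CCC/C(C)=C\[Cu] | intermediate (not isolated)
6 | (1Z)-1-iodo-2,6-dimethylhepta-1,5-diene | CC(C)=CCC/C(C)=C\I | intermediate
7 | (2E)-3-methylpent-2-en-4-yn-1-ol | C#C/C(C)=C/CO | starting material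
8 | (2E)-3-methylpenta-2,4-dien-1-ol | C=C/C(C)=C/CO | intermediate
9 | 9-[(3E)-5-(9-borabicyclo[3.3.1]nonan-9-yloxy)-3-methylpent-3-en-1-yl]-9-borabicyclo[3.3.1]nonane | C/C(CCB1C2CCCC1CCC2)=C\COB1C2CCCC1CCC2 | intermediate (not isolated)
10 | (2E,6Z)-3,7,11-trimethyldodeca-2,6,10-trien-1-ol [(2E,6Z)-farnesol] | OC/C=C(C)/CC/C=C(C)\CCC=C(C)C | intermediate
11 | [(2S,3S)-3-[(3Z)-4,8-dimethylnona-3,7-dien-1-yl]-3-methyloxiran-2-yl]methanol | OC[C@@H]1O[C@@]1(C)CC/C=C(C)\CCC=C(C)C | intermediate
12 | (2R,3S)-2-(bromomethyl)-3-[(3Z)-4,8-dimethylnona-3,7-dien-1-yl]-3-methyloxirane | BrC[C@@H]1O[C@@]1(C)CC/C=C(C)\CCC=C(C)C | intermediate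
13 | tricyclic epoxonium ion: oxonium oxygen bonded to C2, C3 and C9a (oxirane O–C2–C3 fused to the oxane O–C3–C4–C5–C5a–C9a, which is cis-fused to the bromocyclohexane); C2, C5a, C7, C9a as in 15, C3 as in 12 | C[C@@]13CC[C@@H]2C(C)(C)[C@@H](Br)CC[C@]2(C)[O+]1[C@H]3CBr | intermediate (not isolated)
14 | (2R,5aR,7S,9aS)-7-bromo-2-(bromomethyl)-3,6,6,9a-tetramethyldecahydro-1-benzoxepin-3-ylium | C[C+]1CC[C@@H]2C(C)(C)[C@@H](Br)CC[C@]2(C)O[C@H]1CBr | intermediate (not isolated)
15 | (2R,5aR,7S,9aS)-7-bromo-2-(bromomethyl)-3,6,6,9a-tetramethyl-2,5,5a,6,7,8,9,9a-octahydro-1-benzoxepine | CC1=CC[C@@H]2C(C)(C)[C@@H](Br)CC[C@]2(C)O[C@H]1CBr | target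

## Step count and weak points

Total: 6 steps. Longest linear sequence: 5 steps (1 → 6 → 10 → 11 → 12 → 15, or equally 7 → 8 → 10 → 11 → 12 → 15). The enantiomeric purity of 15 is that of 11.

**Step 6 (the new cascade).** Risks:
- Br+ may go to the central olefin and be opened directly by the epoxide.
- The cyclohexyl cation may lose a proton before the epoxide closes.
- Cation 14 may be trapped by solvent or give the exocyclic-methylene isomer.

Fallback with known reactions only, setting out from 10 and coming back at 15 (it re-enters through the same epoxonium 13). Sharpless epoxidation of 10 with D-(−)-DET (Ti(OiPr)4, t-BuOOH) gives [(2R,3R)-3-[(3Z)-4,8-dimethylnona-3,7-dien-1-yl]-3-methyloxiran-2-yl]methanol F1. PPh3/CBr4 gives (2S,3R)-2-(bromomethyl)-3-[(3Z)-4,8-dimethylnona-3,7-dien-1-yl]-3-methyloxirane F2. Dilute HClO4 in THF/H2O opens the epoxide at the tertiary carbon to (2S,3S,6Z)-1-bromo-3,7,11-trimethyldodeca-6,10-diene-2,3-diol F3. Bromonium cyclisation with Et2SBr·SbCl5Br in MeNO2 at −25 °C is then terminated in the established way by the tertiary hydroxyl (the nerolidol to bromo-caparrapi-oxide reaction). After separation of the two bromonium-face diastereomers this gives the cis-fused oxane (1S)-2-bromo-1-[(2S,4aR,6S,8aS)-6-bromo-2,5,5,8a-tetramethyl-3,4,4a,5,6,7,8,8a-octahydro-2H-chromen-2-yl]ethan-1-ol F4. ClCH2SO2Cl/pyridine converts it into (1S)-2-bromo-1-[(2S,4aR,6S,8aS)-6-bromo-2,5,5,8a-tetramethyl-3,4,4a,5,6,7,8,8a-octahydro-2H-chromen-2-yl]ethyl chloromethanesulfonate F5. Heating F5 with Zn(OAc)2 in aqueous AcOH (Nakata's oxane-to-oxepane ring expansion) lets the ring oxygen displace the sulfonate with inversion, which generates 13 and from it 15 as in step 6. D-Tartrate is used because this route inverts the carbinol carbon once; the C3 configuration is erased at the end.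

**Step 3 (hydroboration/Suzuki coupling with a free dienol).** Risks:
- 9-BBN-H may not discriminate cleanly at the conjugated diene in the presence of the O–B group.
- The homoallylic borane may couple sluggishly with the hindered iodide.

Fallback, setting out from 6 and coming back at 10, with C1–C3 built by alkyne carbometalation instead. Negishi coupling of 6 with [4-(trimethylsilyl)but-3-yn-1-yl]zinc bromide F6 (made from 4-bromo-1-(trimethylsilyl)but-1-yne and zinc dust/LiCl; Pd(PPh3)4 cat., THF) gives trimethyl[(5Z)-6,10-dimethylundeca-5,9-dien-1-yn-1-yl]silane F7. K2CO3/MeOH gives (5Z)-6,10-dimethylundeca-5,9-dien-1-yne F8. Zr-catalysed syn-methylalumination (Me3Al, Cp2ZrCl2, CH2Cl2), followed in the same flask by n-BuLi and paraformaldehyde, gives 10 with the 2E geometry. This also removes the need for 8 and step 2.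

**Step 5 (OH → Br next to an acid-sensitive trisubstituted epoxide).** Risks:
- Bromide or HBr may open the epoxide.
- The CH2Br group makes the epoxide a poorer nucleophile for step 6.

Fallback, setting out from 11 and coming back at 15, with the order of the last two operations reversed. The cascade of step 6 is run on 11 itself (NBS, HFIP, 4 Å MS, 0 °C) to give [(2R,5aR,7S,9aS)-7-bromo-3,6,6,9a-tetramethyl-2,5,5a,6,7,8,9,9a-octahydro-1-benzoxepin-2-yl]methanol F9. Its primary alcohol is then converted into the bromide with PPh3/CBr4 to give 15.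

## Further compounds

F1 | step 6 | [(2R,3R)-3-[(3Z)-4,8-dimethylnona-3,7-dien-1-yl]-3-methyloxiran-2-yl]methanol | OC[C@H]1O[C@]1(C)CC/C=C(C)\CCC=C(C)C
F2 | step 6 | (2S,3R)-2-(bromomethyl)-3-[(3Z)-4,8-dimethylnona-3,7-dien-1-yl]-3-methyloxirane | BrC[C@H]1O[C@]1(C)CC/C=C(C)\CCC=C(C)C
F3 | step 6 | (2S,3S,6Z)-1-bromo-3,7,11-trimethyldodeca-6,10-diene-2,3-diol | BrC[C@@H](O)[C@@](C)(O)CC/C=C(C)\CCC=C(C)C
F4 | step 6 | (1S)-2-bromo-1-[(2S,4aR,6S,8aS)-6-bromo-2,5,5,8a-tetramethyl-3,4,4a,5,6,7,8,8a-octahydro-2H-chromen-2-yl]ethan-1-ol | C[C@@]1([C@H](O)CBr)CC[C@@H]2C(C)(C)[C@@H](Br)CC[C@]2(C)O1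
F5 | step 6 | (1S)-2-bromo-1-[(2S,4aR,6S,8aS)-6-bromo-2,5,5,8a-tetramethyl-3,4,4a,5,6,7,8,8a-octahydro-2H-chromen-2-yl]ethyl chloromethanesulfonate | C[C@@]1([C@H](OS(=O)(=O)CCl)CBr)CC[C@@H]2C(C)(C)[C@@H](Br)CC[C@]2(C)O1
F6 | step 3 | [4-(trimethylsilyl)but-3-yn-1-yl]zinc bromide | C[Si](C)(C)C#CCC[Zn]Br
F7 | step 3 | trimethyl[(5Z)-6,10-dimethylundeca-5,9-dien-1-yn-1-yl]silane | C[Si](C)(C)C#CCC/C=C(C)\CCC=C(C)C
F8 | step 3 | (5Z)-6,10-dimethylundeca-5,9-dien-1-yne | C#CCC/C=C(C)\CCC=C(C)C
F9 | step 5 | [(2R,5aR,7S,9aS)-7-bromo-3,6,6,9a-tetramethyl-2,5,5a,6,7,8,9,9a-octahydro-1-benzoxepin-2-yl]methanol | CC1=CC[C@@H]2C(C)(C)[C@@H](Br)CC[C@]2(C)O[C@H]1CO
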